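**Strategy**

The cyclohexenone ring is cut at C4–C5 and C6–C1 (numbering of the 7-oxabicyclo[4.1.0]hept-3-en-2-one core): a 2,3,5-trisubstituted furan supplies C1, C2, C3 and C4, and an (E)-2-bromovinylboron unit supplies C5 and C6. The key step, a boron-tethered intramolecular Diels–Alder reaction of the furan, forms both bonds and places the C5 oxygen (after C–B oxidation) and a C6 bromide trans to each other. It exploits the 1,4-relation between C4 and the epoxide oxygen O7 on C1: O7 is the furan oxygen and temporarily bridges C1 and C4. Base later ejects O7 from C4, giving the C3=C4 enone, and O7 closes onto C6 to form the epoxide cis to C5–OH. The precursor is the mixed boronate of a 5-farnesyl-4-methoxyfurfuryl alcohol.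

Key step: step 5

Remark on atom labels: C1–C6 and O7 always mean the atoms of the target core (C1 = epoxide carbon bearing the farnesyl chain, C2 = C=O, C3 = CH=, C4 = carbon bearing CH2O, C5 = CHOH, C6 = epoxide CH).

Remark on configuration: compounds 11, 12 and 13 form as racemates. Their SMILES show the enantiomer carried on after the resolution in step 6.

**Route**

Step 1
Reactants: 1 4-bromofuran-2-carbaldehyde
Product: 2 (4-bromofuran-2-yl)methanol
Conditions: NaBH4, MeOH, 0 °C
Reagents that add atoms: none
Why: Borohydride reduction of the aldehyde should give the furfuryl alcohol whose CH2OH becomes the C4 hydroxymethyl group; no stereocenter is formed.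

Step 2
Reactants: 2 (4-bromofuran-2-yl)methanol
Product: 3 (4-methoxyfuran-2-yl)methanol
Conditions: NaOMe (5 equiv), CuBr (10 mol %), MeOH–DMF, 100 °C
Reagents that add atoms: sodium methoxide [Na+].[O-]C
Why: Copper-catalysed Ullmann-type methoxylation of the β-bromofuran should install the enol-ether oxygen that later becomes the C2 carbonyl, the hydroxymethyl group being carried as its alkoxide.

Step 3
Reactants: 3 (4-methoxyfuran-2-yl)methanol; 4 (2E,6E)-farnesyl bromide
Product: 6 {4-methoxy-5-[(2E,6E)-3,7,11-trimethyldodeca-2,6,10-trien-1-yl]furan-2-yl}methanol, via dilithiated furan 5 (not isolated)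
Conditions: n-BuLi (2.1 equiv), THF, −78 → 0 °C; then 4, −78 °C → rt; H2O
Reagents that add atoms: none
Why: O-deprotonation followed by α-lithiation at the furan carbon flanked by the ring oxygen and the methoxy group, then SN2 alkylation of the furyllithium with the allylic bromide, should attach the farnesyl chain with its E,E geometry unchanged.

Step 4
Reactants: 7 (E)-(2-bromovinyl)trimethylsilane
Product: 9 diisopropyl [(E)-2-bromovinyl]boronate, via dibromoborane 8 (not isolated)
Conditions: BBr3, CH2Cl2, 0 °C → rt; then i-PrOH (2.2 equiv), Et3N (2.2 equiv), −78 °C → rt; distillation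
Reagents that add atoms: boron tribromide BrB(Br)Br; propan-2-ol CC(C)O
Why: Ipso borodesilylation of the vinylsilane proceeds with retention of the E geometry, and alcoholysis of the two B–Br bonds should give an exchangeable boronic ester.

Step 5
Reactants: 6 {4-methoxy-5-[(2E,6E)-3,7,11-trimethyldodeca-2,6,10-trien-1-yl]furan-2-yl}methanol; 9 diisopropyl [(E)-2-bromovinyl]boronate
Product: 13 rac-(1S,4S,5R,6S)-6-bromo-5-hydroxy-4-(hydroxymethyl)-1-[(2E,6E)-3,7,11-trimethyldodeca-2,6,10-trien-1-yl]-7-oxabicyclo[2.2.1]heptan-2-one, via mixed boronate 10 (not isolated), via cycloadduct 11 (not isolated), via diol enol ether 12 (not isolated)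
Conditions: 9 (1.5 equiv), 4 Å MS, toluene, 23 → 50 °C; then 30% H2O2, aq. NaHCO3, THF, 0 °C; Na2S2O3; then 1 M HCl (pH 2), THF–H2O, 0 °C
Reagents that add atoms: hydrogen peroxide OO; water O
Why: Proposed new method: transesterification ties alcohol 6 to the dienophile as mixed boronate 10, whose furan (4π) and bromovinyl (2π) units then combine in a concerted, thermally allowed suprafacial [4+2] cycloaddition that forms C4–C5 and C6–C1; the closest known reaction types are the alkenylboronate-tethered intramolecular Diels–Alder reaction of 2,4-dien-1-ols and the intramolecular Diels–Alder reaction of furfuryl allyl ethers, neither yet shown for a furan joined to a β-haloalkenylboronate. The event closes the six-membered carbocycle by [4+2] addition across the two furan α-carbons, which makes the furan oxygen the one-atom bridge of a 7-oxanorbornene, and closes the five-membered 1,2-oxaborolane through the C–O–B tether in an exo-fused mode. Regiochemistry is fixed by the three-atom tether (boron-bearing carbon to the CH2O-bearing furan carbon) and is electronically matched, since the methoxy-activated furan carbon bonds to the carbon β to boron. The short tether can reach only the exo position, so boron on C5 is syn to the oxygen bridge, the E geometry of the dienophile puts bromine on C6 endo and trans to boron, the bridgeheads C1 and C4 follow from the bicycle, and the four centres arise as a racemate that is resolved in step 6. Peroxide then replaces boron by oxygen with retention (C5–OH), which also frees the primary alcohol, and dilute acid hydrolyses the bicyclic enol ether to the C2 ketone, which stops cycloreversion. The farnesyl olefins must neither compete as dienophiles nor be oxidised, which their remote unactivated position and the use of buffered H2O2 (no peracid) should secure.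

Step 6
Reactants: 13 rac-(1S,4S,5R,6S)-6-bromo-5-hydroxy-4-(hydroxymethyl)-1-farnesyl-7-oxabicyclo[2.2.1]heptan-2-one
Product: 14 bis[(1S,4R)-camphanate] of the (1S,4S,5R,6S)-enantiomer of 13
Conditions: (1S)-(−)-camphanic chloride (2.4 equiv), pyridine, DMAP (cat.), CH2Cl2, 0 °C → rt; diastereomers separated by chromatography and crystallisation
Reagents that add atoms: (1S)-(−)-camphanic chloride O=C(Cl)[C@@]12CC[C@@](C)(C(=O)O1)C2(C)C
Why: Acylation of both hydroxyls with the enantiopure acid chloride (classical resolution through diastereomeric esters) should give two separable diastereomers, the one with the (1S,4S,5R,6S) bicycle (to be assigned by X-ray against the camphanate centres) being carried on, and the esters also block the C5 oxygen for step 7.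

Step 7
Reactants: 14 bis-camphanate of the bromo ketone
Product: 15 [(1R,5R,6R)-5-(camphanoyloxy)-2-oxo-1-farnesyl-7-oxabicyclo[4.1.0]hept-3-en-4-yl]methyl camphanate
Conditions: DBU (1.5 equiv), CH2Cl2, 0 °C
Reagents that add atoms: none
Why: E1cB β-elimination of the oxygen bridge from the C3 enolate should create the C3=C4 enone and the C1 alkoxide, which displaces the anti C6 bromide by intramolecular SN2 (3-exo-tet, inversion at C6), so the epoxide is fixed cis to the C5 oxygen while C1 and C5 keep their configuration.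

Step 8
Reactants: 15 epoxy enone bis-camphanate
Product: 16 (1R,5R,6R)-5-hydroxy-4-(hydroxymethyl)-1-[(2E,6E)-3,7,11-trimethyldodeca-2,6,10-trien-1-yl]-7-oxabicyclo[4.1.0]hept-3-en-2-one
Conditions: K2CO3, MeOH, 0 °C
Reagents that add atoms: none
Why: Carbonate-catalysed methanolysis (transesterification) of the two α-oxygenated, hence activated, esters should free both hydroxyls without touching the stereocentres.

Step 9
Reactants: 17 (R)-mevalonolactone
Product: 19 [2-(trimethylsilyl)ethoxy]methyl (3R)-3,5-dihydroxy-3-methylpentanoate, via potassium mevalonate 18 (not isolated)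
Conditions: KOH (1.0 equiv), H2O, rt; evaporation; SEMCl, DMF, 0 °C
Reagents that add atoms: potassium hydroxide [K+].[OH-]; 2-(trimethylsilyl)ethoxymethyl chloride C[Si](C)(C)CCOCCl
Why: Saponification of the δ-lactone and O-alkylation of the carboxylate with the chloromethyl ether should protect the original carboxyl group (the future free acid) while leaving the quaternary stereocentre from the chiral pool untouched.

Step 10
Reactants: 19 SEM (3R)-mevalonate
Product: 20 (3R)-3-hydroxy-3-methyl-5-oxo-5-{[2-(trimethylsilyl)ethoxy]methoxy}pentanoic acid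
Conditions: TEMPO (0.2 equiv), PhI(OAc)2 (2.2 equiv), MeCN–pH 7 buffer, rt
Reagents that add atoms: water O
Why: Oxoammonium (TEMPO) oxidation of the primary alcohol through the aldehyde hydrate should give the acid and leave the tertiary alcohol alone, so the two arms of the hydroxymethylglutarate stay differentiated and the stereocentre is kept.

Step 11
Reactants: 16 epoxy enone diol; 20 mono-protected (3R)-hydroxymethylglutaric acid
Product: 21 1-{[(1R,5R,6R)-5-hydroxy-2-oxo-1-farnesyl-7-oxabicyclo[4.1.0]hept-3-en-4-yl]methyl} 5-{[2-(trimethylsilyl)ethoxy]methyl} (3R)-3-hydroxy-3-methylpentanedioate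
Conditions: 20 (1.1 equiv), EDC·HCl, DMAP (cat.), CH2Cl2, −20 → 0 °C
Reagents that add atoms: none
Why: Steglich esterification should acylate the primary allylic alcohol in preference to the flanked secondary C5 alcohol and the tertiary alcohol of the acid; no stereocentre is affected.

Step 12
Reactants: 21 SEM ester
Product: 22 (3S)-3-hydroxy-5-{[(1R,5R,6R)-5-hydroxy-2-oxo-1-[(2E,6E)-3,7,11-trimethyldodeca-2,6,10-trien-1-yl]-7-oxabicyclo[4.1.0]hept-3-en-4-yl]methoxy}-3-methyl-5-oxopentanoic acid
Conditions: 48% aq. HF, MeCN, 0 °C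
Reagents that add atoms: none
Why: Fluoride-induced fragmentation of the silylethoxymethyl ester (loss of Me3SiF, ethene and formaldehyde) should free the acid under conditions the epoxy enone, the allylic ester and the olefins tolerate; the descriptor at the side-chain centre changes from R to S only because the priorities of the two arms swap.

**Compound list**

1 | 4-bromofuran-2-carbaldehyde | O=Cc1cc(Br)co1 | starting material
2 | (4-bromofuran-2-yl)methanol | OCc1cc(Br)co1 | intermediate
3 | (4-methoxyfuran-2-yl)methanol | COc1coc(CO)c1 | intermediate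
4 | (2E,6E)-farnesyl bromide | BrC/C=C(\C)CC/C=C(\C)CCC=C(C)C | starting material
5 | lithium (5-lithio-4-methoxyfuran-2-yl)methoxide (not isolated) | [Li]OCc1cc(OC)c([Li])o1 | intermediate
6 | {4-methoxy-5-[(2E,6E)-3,7,11-trimethyldodeca-2,6,10-trien-1-yl]furan-2-yl}methanol | OCc1cc(OC)c(C/C=C(\C)CC/C=C(\C)CCC=C(C)C)o1 | intermediate
7 | (E)-(2-bromovinyl)trimethylsilane | C[Si](C)(C)/C=C/Br | starting material
8 | (E)-(2-bromovinyl)dibromoborane (not isolated) | BrB(Br)/C=C/Br | intermediate
9 | diisopropyl [(E)-2-bromovinyl]boronate | CC(C)OB(OC(C)C)/C=C/Br | intermediate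
10 | isopropyl (5-farnesyl-4-methoxyfuran-2-yl)methyl [(E)-2-bromovinyl]boronate (not isolated) | CC(C)OB(/C=C/Br)OCc1cc(OC)c(C/C=C(\C)CC/C=C(\C)CCC=C(C)C)o1 | intermediate
11 | racemic exo-fused 1,2-oxaborolane cycloadduct: 7-oxanorbornene with B on C5 syn to the bridge, Br on C6 endo (not isolated) | CC(C)OB1OC[C@@]23O[C@@](C/C=C(\C)CC/C=C(\C)CCC=C(C)C)(C(OC)=C2)[C@@H](Br)[C@@H]31 | intermediate
12 | rac-(1S,4S,5R,6S)-6-bromo-4-(hydroxymethyl)-2-methoxy-1-farnesyl-7-oxabicyclo[2.2.1]hept-2-en-5-ol (not isolated) | OC[C@@]12O[C@@](C/C=C(\C)CC/C=C(\C)CCC=C(C)C)(C(OC)=C1)[C@@H](Br)[C@@H]2O | intermediate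
13 | rac-(1S,4S,5R,6S)-6-bromo-5-hydroxy-4-(hydroxymethyl)-1-farnesyl-7-oxabicyclo[2.2.1]heptan-2-one | OC[C@@]12O[C@@](C/C=C(\C)CC/C=C(\C)CCC=C(C)C)(C(=O)C1)[C@@H](Br)[C@@H]2O | intermediate
14 | (1S,4S,5R,6S)-6-bromo-4-{[(1S,4R)-camphanoyloxy]methyl}-2-oxo-1-farnesyl-7-oxabicyclo[2.2.1]heptan-5-yl (1S,4R)-camphanate | O=C(OC[C@@]12O[C@@](C/C=C(\C)CC/C=C(\C)CCC=C(C)C)(C(=O)C1)[C@@H](Br)[C@@H]2OC(=O)[C@@]34CC[C@@](C)(C(=O)O3)C4(C)C)[C@@]56CC[C@@](C)(C(=O)O5)C6(C)C | intermediate
15 | [(1R,5R,6R)-5-{[(1S,4R)-camphanoyl]oxy}-2-oxo-1-farnesyl-7-oxabicyclo[4.1.0]hept-3-en-4-yl]methyl (1S,4R)-camphanate | CC(C)=CCC/C(C)=C/CC/C(C)=C/C[C@@]12O[C@@H]1[C@H](OC(=O)[C@@]34CC[C@@](C)(C(=O)O3)C4(C)C)C(COC(=O)[C@@]56CC[C@@](C)(C(=O)O5)C6(C)C)=CC2=O | intermediate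
16 | (1R,5R,6R)-5-hydroxy-4-(hydroxymethyl)-1-[(2E,6E)-3,7,11-trimethyldodeca-2,6,10-trien-1-yl]-7-oxabicyclo[4.1.0]hept-3-en-2-one | CC(C)=CCC/C(C)=C/CC/C(C)=C/C[C@@]12O[C@@H]1[C@H](O)C(CO)=CC2=O | intermediate
17 | (R)-mevalonolactone | C[C@@]1(O)CCOC(=O)C1 | starting material
18 | potassium (3R)-3,5-dihydroxy-3-methylpentanoate (not isolated) | C[C@@](O)(CCO)CC(=O)[O-].[K+] | intermediate
19 | [2-(trimethylsilyl)ethoxy]methyl (3R)-3,5-dihydroxy-3-methylpentanoate | C[C@@](O)(CCO)CC(=O)OCOCC[Si](C)(C)C | intermediate
20 | (3R)-3-hydroxy-3-methyl-5-oxo-5-{[2-(trimethylsilyl)ethoxy]methoxy}pentanoic acid | C[C@@](O)(CC(=O)O)CC(=O)OCOCC[Si](C)(C)C | intermediate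
21 | 1-{[(1R,5R,6R)-5-hydroxy-2-oxo-1-farnesyl-7-oxabicyclo[4.1.0]hept-3-en-4-yl]methyl} 5-{[2-(trimethylsilyl)ethoxy]methyl} (3R)-3-hydroxy-3-methylpentanedioate | CC(C)=CCC/C(C)=C/CC/C(C)=C/C[C@@]12O[C@@H]1[C@H](O)C(COC(=O)C[C@@](C)(O)CC(=O)OCOCC[Si](C)(C)C)=CC2=O | intermediate
22 | (3S)-3-hydroxy-5-{[(1R,5R,6R)-5-hydroxy-2-oxo-1-[(2E,6E)-3,7,11-trimethyldodeca-2,6,10-trien-1-yl]-7-oxabicyclo[4.1.0]hept-3-en-4-yl]methoxy}-3-methyl-5-oxopentanoic acid | CC(C)=CCC/C(C)=C/CC/C(C)=C/C[C@@]12O[C@@H]1[C@H](O)C(COC(=O)C[C@@](C)(O)CC(=O)O)=CC2=O | target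

**Step count and risks**

Total step count: 12. Longest linear sequence: 9 steps (steps 1, 2, 3, 5, 6, 7, 8, 11, 12).

Steps most likely to fail:

1. Step 5 (Proposed new method). The tethered cycloaddition may not occur below the temperature at which the electron-rich furan or the adduct decomposes, the adduct may revert once the tether is cleaved, or the β-bromo organoboron intermediate may lose bromide before oxidation. The fallback makes the same two ring bonds in one operation by the known thermal Diels–Alder reaction of a furan with vinylene carbonate. It sets out from 6 and comes back at 15.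
   - Silylation (TBSCl, imidazole) should give the silyl ether F1.
   - Heating with vinylene carbonate (neat, 90 °C) and separation from the exo isomer should give the endo cyclic carbonate F2.
   - K2CO3/MeOH should free the endo,endo-diol F3; no ketone is present yet, so the bridge stays.
   - MsCl/Et3N should give the bis-mesylate F4.
   - Aqueous oxalic acid should unmask the keto bis-mesylate F5.
   - DBU should trigger the same bridge-opening and epoxide-closing cascade as in step 7, the C1 alkoxide displacing the anti C6 mesylate, to give the epoxy enone anti-mesylate F6.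
   - CsOAc/18-crown-6 should invert C5 by SN2 to the syn acetate F7.
   - K2CO3/MeOH and then HF·pyridine should give racemic diol F8.
   - Acylation of F8 with (1S)-camphanic chloride and separation of the diastereomers returns to the route at 15.

2. Step 7. Direct base treatment may cause γ-deprotonation at C5 of the product with opening of the new epoxide, or acyl migration from the C5 ester to the C1 alkoxide before ring closure. The fallback splits the cascade into a soft enolisation and a separate fluoride-triggered closure. It sets out from 14 and comes back at 15.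
   - TMSOTf/Et3N (CH2Cl2, −78 → 0 °C) should open the bridge through the silyl enol ether and trap the C1 oxygen as the ring-opened trimethylsilyl ether F9.
   - Buffered fluoride (TBAF/AcOH, THF, 0 °C) should then release the C1 alkoxide next to the anti bromide and close the epoxide to 15.

3. Step 8. Methanolysis of two hindered esters may be slower than base-induced decomposition of the epoxy enone. The fallback removes the resolving esters where base is harmless and carries silyl ethers through the cascade. It sets out from 12 (isolated instead of being hydrolysed in the pot) and comes back at 16.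
   - (1S)-Camphanic chloride/pyridine and separation should give the bis-camphanate of the enol ether F10.
   - K2CO3/MeOH should remove both esters while no ketone is present (single-enantiomer 12), and dilute HCl should give single-enantiomer 13; both have the structures already in the compound list.
   - TESCl/imidazole should give the bis(triethylsilyl) ether F11.
   - DBU should give the silyl-protected epoxy enone F12.
   - HF·pyridine returns to the route at 16.

**Further compounds**

F1 | step 5 | tert-butyl{[4-methoxy-5-farnesylfuran-2-yl]methoxy}dimethylsilane | CC(C)(C)[Si](C)(C)OCc1cc(OC)c(C/C=C(\C)CC/C=C(\C)CCC=C(C)C)o1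
F2 | step 5 | racemic endo cyclic carbonate cycloadduct (carbonate oxygens on C5 and C6 anti to the bridge) | CC(C)(C)[Si](C)(C)OC[C@@]12O[C@@](C/C=C(\C)CC/C=C(\C)CCC=C(C)C)(C(OC)=C1)[C@H]3OC(=O)O[C@H]32
F3 | step 5 | racemic endo,endo-diol enol ether | CC(C)(C)[Si](C)(C)OC[C@@]12O[C@@](C/C=C(\C)CC/C=C(\C)CCC=C(C)C)(C(OC)=C1)[C@@H](O)[C@H]2O
F4 | step 5 | racemic bis-mesylate enol ether | CC(C)(C)[Si](C)(C)OC[C@@]12O[C@@](C/C=C(\C)CC/C=C(\C)CCC=C(C)C)(C(OC)=C1)[C@@H](OS(C)(=O)=O)[C@H]2OS(C)(=O)=O
F5 | step 5 | racemic keto bis-mesylate | CC(C)(C)[Si](C)(C)OC[C@@]12O[C@@](C/C=C(\C)CC/C=C(\C)CCC=C(C)C)(C(=O)C1)[C@@H](OS(C)(=O)=O)[C@H]2OS(C)(=O)=O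
F6 | step 5 | racemic epoxy enone with the C5 mesylate anti to the epoxide | CC(C)=CCC/C(C)=C/CC/C(C)=C/C[C@@]12O[C@@H]1[C@@H](OS(C)(=O)=O)C(CO[Si](C)(C)C(C)(C)C)=CC2=O
F7 | step 5 | racemic epoxy enone with the C5 acetate syn to the epoxide | CC(C)=CCC/C(C)=C/CC/C(C)=C/C[C@@]12O[C@@H]1[C@H](OC(C)=O)C(CO[Si](C)(C)C(C)(C)C)=CC2=O
F8 | step 5 | racemic 16 | CC(C)=CCC/C(C)=C/CC/C(C)=C/C[C@@]12O[C@@H]1[C@H](O)C(CO)=CC2=O
F9 | step 7 | ring-opened C1 trimethylsilyl ether: 6-bromo-cyclohex-2-enone bis-camphanate | C[Si](C)(C)O[C@@]1(C/C=C(\C)CC/C=C(\C)CCC=C(C)C)C(=O)C=C(COC(=O)[C@@]23CC[C@@](C)(C(=O)O2)C3(C)C)[C@@H](OC(=O)[C@@]45CC[C@@](C)(C(=O)O4)C5(C)C)[C@@H]1Br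
F10 | step 8 | bis[(1S,4R)-camphanate] of the (1S,4S,5R,6S)-enantiomer of 12 | O=C(OC[C@@]12O[C@@](C/C=C(\C)CC/C=C(\C)CCC=C(C)C)(C(OC)=C1)[C@@H](Br)[C@@H]2OC(=O)[C@@]34CC[C@@](C)(C(=O)O3)C4(C)C)[C@@]56CC[C@@](C)(C(=O)O5)C6(C)C
F11 | step 8 | bis(triethylsilyl) ether of single-enantiomer 13 | CC[Si](CC)(CC)OC[C@@]12O[C@@](C/C=C(\C)CC/C=C(\C)CCC=C(C)C)(C(=O)C1)[C@@H](Br)[C@@H]2O[Si](CC)(CC)CC
F12 | step 8 | bis(triethylsilyl) ether of 16 | CC(C)=CCC/C(C)=C/CC/C(C)=C/C[C@@]12O[C@@H]1[C@H](O[Si](CC)(CC)CC)C(CO[Si](CC)(CC)CC)=CC2=O
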